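## Retrosynthetic overview

1. Succinimide ring last: neutral hydration of a nitrile and N-acyl transfer from an Evans syn-aldol adduct (C12–C13 bond) made on a C6-keto C12-aldehyde.
2. Rings A and B in one step (A, then B): cation–olefin bicyclisation started by ionising a tertiary methyl ether next to a pre-set (2R,3R)-dichloride, relayed through the (E)-C5=C10 olefin, ended by a 2-substituted allylsilane that leaves the 8(17)-methylene. A C6 silyloxy group is carried through as the latent ketone.
3. Acyclic precursor: silylmethyl-carbocupration/ethylene oxide trapping of a homopropargylic ether; asymmetric propargylation of an enal sets C6.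
4. Dichloro-enal: organocatalytic α-chlorination (C3), Cornforth-selective propargylation, invertive chlorination (C2), Zr-carboalumination.

Assumptions: labdane numbering is used for locants (decalin C1–C10, exocyclic CH2 = C17, side chain C11–C13, imide C14–C16); α is the face opposite the C10 methyl. For the two organocatalysts (steps 2 and 7) the required product configuration is stated; the antipode named is the one expected to give it from the usual sense of induction, and the other antipode is used if that sense is reversed.

## Route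

**Step 1**
Reactants: 1, 3-methoxy-3-methylbutan-1-ol
Product: 2, 3-methoxy-3-methylbutanal
Conditions: TEMPO (cat.), PhI(OAc)2, CH2Cl2, rt
Reagents that add atoms: none
Why: Chemoselective TEMPO oxidation of the primary alcohol; the tertiary methyl ether (the future C4 leaving group) is inert.

**Step 2**
Reactants: 2
Product: 3, (R)-2-chloro-3-methoxy-3-methylbutanal
Conditions: (5R)-5-benzyl-2,2,3-trimethylimidazolidin-4-one·TFA (10 mol %), 2,3,4,5,6,6-hexachlorocyclohexa-2,4-dienone, acetone, −30 °C; used crude
Reagents that add atoms: 2,3,4,5,6,6-hexachlorocyclohexa-2,4-dien-1-one, O=C1C(Cl)=C(Cl)C(Cl)=C(Cl)C1(Cl)Cl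
Why: Enamine-catalysed asymmetric α-chlorination (MacMillan type), which tolerates tert-alkyl acetaldehydes; the catalyst sets the C3–Cl centre (R), and methoxide is too poor a leaving group for E1cB loss.

**Step 3**
Reactants: 3; 4, allenylboronic acid pinacol ester
Product: 5, (4S,5S)-5-chloro-6-methoxy-6-methylhept-1-yn-4-ol (anti-chlorohydrin)
Conditions: toluene, 4 Å MS, 0 °C → rt
Reagents that add atoms: 4, C=C=CB1OC(C)(C)C(C)(C)O1
Why: SE2′ propargylation through a closed six-membered transition state; Cornforth–Evans control (C–Cl anti to C=O, attack opposite the bulky CMe2OMe group) gives the 1,2-anti chlorohydrin and sets the C2 carbinol.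

**Step 4**
Reactants: 5
Product: 6, (4R,5R)-4,5-dichloro-6-methoxy-6-methylhept-1-yne
Conditions: 1-chloro-N,N,2-trimethylprop-1-enylamine (Ghosez reagent), CH2Cl2, 0 °C → rt
Reagents that add atoms: Ghosez reagent, CC(C)=C(Cl)N(C)C
Why: SN2 deoxychlorination with inversion at the non-neopentyl carbinol turns the anti-chlorohydrin into the syn (2R,3R)-dichloride, which becomes trans-diequatorial in the ring.

**Step 5**
Reactants: 6
Product: 7, (2E,5R,6R)-5,6-dichloro-7-methoxy-3,7-dimethyloct-2-en-1-ol
Conditions: AlMe3, Cp2ZrCl2 (cat.), H2O (1 equiv), CH2Cl2, −25 → 0 °C; then n-BuLi, (CH2O)n, THF, −78 °C → rt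
Reagents that add atoms: trimethylaluminium, C[Al](C)C; paraformaldehyde (as formaldehyde), C=O
Why: Negishi Zr-catalysed syn-carboalumination places Me on the internal carbon, and hydroxymethylation of the alkenylalanate gives the E-trisubstituted C5=C10 olefin stereospecifically; the water-accelerated low-temperature protocol limits contact of AlMe3 with the tertiary ether.

**Step 6**
Reactants: 7
Product: 8, (2E,5R,6R)-5,6-dichloro-7-methoxy-3,7-dimethyloct-2-enal
Conditions: MnO2, CH2Cl2, rt
Reagents that add atoms: none
Why: Neutral allylic oxidation keeps the E geometry and avoids the base-promoted vinylogous loss of HCl that this δ-chloro enal would undergo.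

**Step 7**
Reactants: 8; 4
Product: 9, (4S,5E,8R,9R)-8,9-dichloro-10-methoxy-6,10-dimethylundec-5-en-1-yn-4-ol (6S in labdane numbering)
Conditions: (S)-TRIP phosphoric acid (10 mol %), 4 Å MS, toluene, −20 °C
Reagents that add atoms: 4, C=C=CB1OC(C)(C)C(C)(C)O1
Why: Chiral-phosphoric-acid-catalysed propargylboration (1,2-addition, Si-face) sets the C6 carbinol by catalyst control, since the dichloride is too remote to interfere.

**Step 8**
Reactants: 9
Product: 10, the C6 triisopropylsilyl ether of 9
Conditions: TIPSOTf, 2,6-lutidine, CH2Cl2, −78 → 0 °C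
Reagents that add atoms: TIPSOTf, CC(C)[Si](C(C)C)(C(C)C)OS(=O)(=O)C(F)(F)F
Why: Standard silylation; the bulky, weakly Lewis-basic TIPS ether is chosen so that this allylic oxygen neither chelates copper in step 9 nor ionises in step 11.

**Step 9**
Reactants: 10; 11, (trimethylsilyl)methylmagnesium chloride; 12, ethylene oxide
Product: 13, (3Z,6S,7E,10R,11R)-10,11-dichloro-12-methoxy-8,12-dimethyl-6-(triisopropylsilyloxy)-4-[(trimethylsilyl)methyl]trideca-3,7-dien-1-ol
Conditions: 11, CuBr·SMe2, Et2O/Me2S, −40 °C; add 10, −20 → 10 °C; then 12 (excess), −40 → 0 °C; aq. NH4Cl/NH3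
Reagents that add atoms: 11, C[Si](C)(C)C[Mg]Cl; 12, C1CO1
Why: Normant syn-carbocupration puts Me3SiCH2 on the internal alkyne carbon (C8) and Cu on C9, and the vinylcopper opens ethylene oxide with retention, so C11 ends cis to CH2SiMe3 (the farnesyl-like geometry needed for an equatorial C9 side chain); the β-hydrogen-free silylmethylcopper can be warmed without decomposition.

**Step 10**
Reactants: 13
Product: 14, the primary tert-butyldimethylsilyl ether of 13
Conditions: TBSCl, imidazole, DMF, rt
Reagents that add atoms: TBSCl, CC(C)(C)[Si](C)(C)Cl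
Why: Routine protection so the primary hydroxyl cannot trap the C8 cation or quench the Lewis acid in the cyclisation.

**Step 11 (key step)**
Reactants: 14
Product: 15, 2α,3β-dichloro-6α-(triisopropylsilyloxy)-12-(tert-butyldimethylsilyloxy)-13,14,15,16-tetranorlabd-8(17)-ene (2R,3R,5R,6S,9S,10R; trans-decalin, 5α-H, 9α-H, 10β-Me)
Conditions: TMSNTf2 (0.3 equiv), 2,6-di-tert-butyl-4-methylpyridine (0.3 equiv), CH2Cl2 (5 mM), −78 → −40 °C
Reagents that add atoms: none
Why: Proposed new method: Me3Si+ silylates the least hindered ether oxygen (OMe, not the bulky OTIPS) and expels MeOSiMe3 to give the C4 tertiary cation, which the C3 chlorine bridges as a chloriranium-type ion (the intermediate of chloronium-induced polyene cyclisations); the closest known reaction types are halonium-initiated and tertiary-ether/acetal-initiated cation–olefin cyclisations terminated by allylsilanes. A chair–chair transition state with both C–Cl bonds equatorial (C3–Cl anti to the forming C4–C5 bond) lets the E-C5=C10 olefin and then the allylsilane add anti, so the existing dichloride fixes C5, C10 and C9 (side chain equatorial); the 6S-OTIPS group is matched (C6–H in the A1,3 position, OSi equatorial), and loss of Me3Si+ gives only the 8(17)-methylene and regenerates the silyl Lewis acid.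

**Step 12**
Reactants: 15
Product: 16, 2α,3β-dichloro-13,14,15,16-tetranorlabd-8(17)-ene-6α,12-diol
Conditions: TBAF, THF, 45 °C
Reagents that add atoms: none
Why: Fluoride cleaves both silyl ethers; the trans-diequatorial dichloride has no anti-periplanar H–C–C–Cl arrangement, so E2 loss of HCl is disfavoured.

**Step 13**
Reactants: 16
Product: 17, 2α,3β-dichloro-6-oxo-13,14,15,16-tetranorlabd-8(17)-en-12-al (keto-aldehyde)
Conditions: Dess–Martin periodinane (3 equiv), NaHCO3, CH2Cl2, 0 °C → rt
Reagents that add atoms: none
Why: Buffered Dess–Martin oxidation of both alcohols gives the β,γ-unsaturated ketone without conjugation and removes the relay stereocentre at C6; C5 stays in the favoured trans-fused (5α-H) configuration.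

**Step 14 (side branch)**
Reactants: 18, (R)-4-benzyl-2-oxazolidinone; 19, 3-cyanopropanoic acid
Product: 20, (R)-4-benzyl-3-(3-cyanopropanoyl)oxazolidin-2-one
Conditions: 19, PivCl, Et3N, THF, −20 °C; then 18, LiCl, rt
Reagents that add atoms: none beyond 18 and 19
Why: Mixed-anhydride N-acylation of the oxazolidinone; the nitrile is a masked primary amide that cannot lactonise with the future C12 hydroxyl.

**Step 15**
Reactants: 17; 20
Product: 21, Evans syn-aldol adduct (12S,13R): the decalin of 17 carrying C11H2–C12H(OH)–C13H(CH2CN)–C(=O)–N[(R)-4-benzyl-2-oxazolidinone]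
Conditions: 20 (1.3 equiv), Bu2BOTf (1.25 equiv), i-Pr2NEt (1.4 equiv), CH2Cl2, −78 → 0 °C; then 17, −78 → −20 °C; pH 7 buffer, MeOH, 30% H2O2, 0 °C
Reagents that add atoms: 20, N#CCCC(=O)N1[C@H](Cc2ccccc2)COC1=O
Why: The Z-boron enolate of the (R)-auxiliary reacts through a Zimmerman–Traxler chair to give the Evans syn adduct, setting C12 (S) and C13 (R) by reagent control; with the imide in excess no free Bu2BOTf/amine remains to enolise the hindered C6 ketone, and the aldehyde is the only reactive carbonyl.

**Step 16**
Reactants: 21
Product: 22, haterumaimide B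
Conditions: [PtH{(PMe2O)2H}(PMe2OH)] (Ghaffar–Parkins catalyst, 5 mol %), EtOH/H2O 4:1, 60–70 °C
Reagents that add atoms: water, O
Why: Proposed new method: neutral Pt-catalysed nitrile hydration (known) gives the C15 primary amide, whose nitrogen then attacks the activated C16 acyl-oxazolidinone (5-exo-trig) and expels the auxiliary to close the succinimide; the closest known type is aminolysis of N-acyl oxazolidinones. C12–OH can only form a strained β-lactone at the activated carbonyl, and the neutral medium spares the β,γ-enone and the C13 centre.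

## Compound list

1 | 3-methoxy-3-methylbutan-1-ol | COC(C)(C)CCO | starting material
2 | 3-methoxy-3-methylbutanal | COC(C)(C)CC=O | intermediate
3 | (R)-2-chloro-3-methoxy-3-methylbutanal | COC(C)(C)[C@@H](Cl)C=O | intermediate
4 | allenylboronic acid pinacol ester | C=C=CB1OC(C)(C)C(C)(C)O1 | starting material
5 | (4S,5S)-5-chloro-6-methoxy-6-methylhept-1-yn-4-ol | COC(C)(C)[C@@H](Cl)[C@@H](O)CC#C | intermediate
6 | (4R,5R)-4,5-dichloro-6-methoxy-6-methylhept-1-yne | COC(C)(C)[C@@H](Cl)[C@H](Cl)CC#C | intermediate
7 | (2E,5R,6R)-5,6-dichloro-7-methoxy-3,7-dimethyloct-2-en-1-ol | COC(C)(C)[C@@H](Cl)[C@H](Cl)C/C(C)=C/CO | intermediate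
8 | (2E,5R,6R)-5,6-dichloro-7-methoxy-3,7-dimethyloct-2-enal | COC(C)(C)[C@@H](Cl)[C@H](Cl)C/C(C)=C/C=O | intermediate
9 | (4S,5E,8R,9R)-8,9-dichloro-10-methoxy-6,10-dimethylundec-5-en-1-yn-4-ol | COC(C)(C)[C@@H](Cl)[C@H](Cl)C/C(C)=C/[C@@H](O)CC#C | intermediate
10 | TIPS ether of 9 | COC(C)(C)[C@@H](Cl)[C@H](Cl)C/C(C)=C/[C@@H](O[Si](C(C)C)(C(C)C)C(C)C)CC#C | intermediate
11 | (trimethylsilyl)methylmagnesium chloride | C[Si](C)(C)C[Mg]Cl | starting material
12 | ethylene oxide | C1CO1 | starting material
13 | (3Z,6S,7E,10R,11R)-allylsilane dienol (see step 9) | COC(C)(C)[C@@H](Cl)[C@H](Cl)C/C(C)=C/[C@@H](O[Si](C(C)C)(C(C)C)C(C)C)C/C(C[Si](C)(C)C)=C/CCO | intermediate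
14 | TBS ether of 13 (cyclisation substrate) | COC(C)(C)[C@@H](Cl)[C@H](Cl)C/C(C)=C/[C@@H](O[Si](C(C)C)(C(C)C)C(C)C)C/C(C[Si](C)(C)C)=C/CCO[Si](C)(C)C(C)(C)C | intermediate
15 | 2α,3β-dichloro-6α-OTIPS-12-OTBS-tetranorlabd-8(17)-ene | C=C1C[C@H](O[Si](C(C)C)(C(C)C)C(C)C)[C@H]2C(C)(C)[C@@H](Cl)[C@H](Cl)C[C@]2(C)[C@H]1CCO[Si](C)(C)C(C)(C)C | intermediate
16 | 2α,3β-dichloro-tetranorlabd-8(17)-ene-6α,12-diol | C=C1C[C@H](O)[C@H]2C(C)(C)[C@@H](Cl)[C@H](Cl)C[C@]2(C)[C@H]1CCO | intermediate
17 | 2α,3β-dichloro-6-oxo-tetranorlabd-8(17)-en-12-al | C=C1CC(=O)[C@H]2C(C)(C)[C@@H](Cl)[C@H](Cl)C[C@]2(C)[C@H]1CC=O | intermediate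
18 | (R)-4-benzyl-2-oxazolidinone | O=C1N[C@H](Cc2ccccc2)CO1 | starting material
19 | 3-cyanopropanoic acid | N#CCCC(=O)O | starting material
20 | (R)-4-benzyl-3-(3-cyanopropanoyl)oxazolidin-2-one | N#CCCC(=O)N1[C@H](Cc2ccccc2)COC1=O | intermediate
21 | (12S,13R) syn-aldol adduct | C=C1CC(=O)[C@H]2C(C)(C)[C@@H](Cl)[C@H](Cl)C[C@]2(C)[C@H]1C[C@H](O)[C@@H](CC#N)C(=O)N1[C@H](Cc2ccccc2)COC1=O | intermediate
22 | haterumaimide B | C=C1CC(=O)[C@H]2C(C)(C)[C@@H](Cl)[C@H](Cl)C[C@]2(C)[C@H]1C[C@H](O)[C@H]1CC(=O)NC1=O | target

## Totals and risks

Total steps: 16. Longest linear sequence: 15 (steps 1–13, 15, 16).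

Three steps most likely to fail, each with a fallback that changes the approach:

1. **Step 11 (dichloride-templated bicyclisation).** The β,γ-dichloro tertiary ether may ionise too slowly, or the allylic C6–OTIPS may ionise instead. Fallback: take the C6 oxygen out of the cyclisation. Make the 6-deoxy polyene from 6 (alkyne → vinyl iodide → sp2–sp3 coupling), cyclise it with proton-loss termination to the Δ7 olefin, then introduce the ketone afterwards by Cr(VI) allylic oxidation to the 7-en-6-one and deconjugation through the C17 dienol silyl ether with kinetic α-protonation.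

2. **Step 9 (silylmethyl-carbocupration / epoxide trapping).** The stabilised Me3SiCH2Cu may add sluggishly or the vinylcopper may not open ethylene oxide cleanly. Fallback: build the terminator from a β-keto ester. Run an asymmetric vinylogous Mukaiyama aldol of enal 8 with the acetoacetate bis-silyl dienolate (sets C6), form the Z-enol triflate, and couple with 11 under Pd catalysis to give the ester-substituted allylsilane. After cyclisation, homologate the C9 ester by one carbon (DIBAL; oxidation; MeOCH=PPh3; H3O+) to the C12 aldehyde.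

3. **Step 16 (and step 15), endgame on the free β,γ-enone.** The amide may not close onto the auxiliary without base, or the enone may conjugate. Fallback: reveal the ketone only after the imide is built. Selectively unmask and oxidise only the primary alcohol of 15, run the aldol with C6–OTIPS in place, protect C12–OH as its allyl carbonate, close the imide (hydration, then mild base is now tolerated), remove TIPS, oxidise C6 with Dess–Martin periodinane, and remove the Alloc group with Pd(0)/PhSiH3 under neutral conditions.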